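All runs are simulated from invented constants, noise included.

In a one-step world the starting material would fall along one exponential from the first moment, and one number, a rate constant times the time, would tell how far it had fallen.

| flask | starting material | second substrate | gas | remark | time |
|---|---|---|---|---|---|
| dusk | 6.9 mM | 24 mM | 10 mM (held) | run made earlier |  |
| spring | 18 mM | 24 mM | 10 mM (held) | run made earlier |  |
| Tuesday's | 8.0 mM | 24.0 mM | 10 mM (held) |  | 6.0 min |
| Friday's | 24 mM | 24.0 mM | 10 mM (held) |  | 25 min |

| run | time / min | target / % | starting material / % |
|---|---|---|---|
| dusk | 1.50 | 1.7 | 97.4 |
| dusk | 5.00 | 9.4 | 86.3 |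
| dusk | 8.00 | 17.2 | 77.9 |
| dusk | 15.0 | 32.7 | 59.6 |
| dusk | 20.0 | 41.2 | 49.4 |
| dusk | 25.0 | 49.1 | 40.7 |
| spring | 1.50 | 1.7 | 97.5 |
| spring | 5.00 | 9.3 | 87.7 |
| spring | 8.00 | 16.7 | 78.4 |
| spring | 15.0 | 31.0 | 60.8 |
| spring | 20.0 | 39.4 | 50.3 |
| spring | 25.0 | 47.0 | 41.8 |

(readings scatter by 0.3 percentage points)

- at the start none of reagent is dissolved
- the earlier runs were read with a standard deviation of 0.3 percentage points
- on the list of suspects stand: starting material + second substrate -> cross product; gas <-> reagent; second substrate + reagent -> second product; starting material + reagent -> target

- the flask that ends with the higher amount of target, in percent of the starting material charged, or "neither" when 2 percentage points or less lies between them (Tuesday's / Friday's / neither)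
- final target, as a percentage of the starting material charged, in Tuesday's
- final target, as a percentage of the starting material charged, in Friday's

The dusk run came close to this. From 8.00 min on, its starting material fell pseudo-first-order with 0.0382 /min, and that line met the full charge at a hold-up of 1.46 min. The spring run gave 0.0370 /min and 1.42 min.

So I folded the constant and the time into a clock number: constant times the time after the hold-up, the natural logarithm of how far the starting material has fallen. For Tuesday's, with dusk's constants, the clock number was 0.173, leaving 84.1%. For Friday's, with spring's constants, it was 0.872, which is 5.03 times Tuesday's.

Between dusk's readings, a share 0.858 of the lost starting material appeared as target. Stepping back from the reading at 8.00 min, I reckoned 11.9% for Tuesday's. Spring's last target, lowered along the trend with charge, gave 45.9% for Friday's.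

Was one number enough? Dusk and spring, at the same time, parted by 2.1 percentage points in target against a scatter of 0.3 points, so it was not enough for the last points. My 45.9% for Friday's at its own time, against 11.9% for Tuesday's at its own time and with a margin of 2 points, still chose Friday's.

The forecast, slightly under me on Tuesday's, gave Friday's, 11.8% and 45.9%: “Time dominates, so Friday's wins”.

The flask gave Friday's, with 12.1% in Tuesday's and 46.5% in Friday's.

    starting material + second substrate → cross product (k = 0.335 /M/min)
    gas ⇌ reagent, rate k2*(csat - [reagent]) (kL = 0.454 /min)
    second substrate + reagent → second product (k = 2.96 /M/min)
    starting material + reagent → target (k = 3.77 /M/min)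

Moving one of Tuesday's settings up or down by the same factor shifted its target by at most this much, among the settings tried: time (4.5 points), then second substrate (0.36 points), then starting material (0.11 points). Tuesday's clock number of 0.173 left 84.1% of the starting material, and the flask held 83.7%. Read at 60.0 min, Tuesday's flask had a clock number of 2.24, which left 10.7%, and the flask held 10.8%.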